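**Retrosynthetic overview** (hexahydroindenone numbering: C4 = ketone carbon, C5/C6 = enone carbons, C7 = ring CH2, C3a/C7a = methyl-bearing fusion carbons)
1. 22 ⇐ 21 (fluoride removes the aryl TIPS ether and the tertiary Teoc carbonate) ⇐ Suzuki allyl–alkenyl coupling of allylic chloride 13 with (Z)-alkenyl boronate 20 (from 4-methoxy-2-methylphenol by Claisen rearrangement and cross-metathesis).
2. 13 ⇐ one-pot cationic [4+2] annulation of a chiral vinylketeniminium (from amide 8) with 1,2-dimethylcyclopentene 9: C4–C3a forms first, then the cyclohexenone closes through C7–C7a; the cyclopentane is bought, the six-membered ring is the only ring made.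
3. Enabling feature: in the cyclohex-2-en-1-one ring, C4 and C7 sit on the two adjacent methyl-bearing fusion carbons C3a/C7a, so C4=C5–C6=C7 is a vinylketene retron and C3a=C7a a symmetrical tetrasubstituted alkene whose tertiary C7a cation is trapped by C7.
4. 8 ⇐ senecioyl amide 3 of trans-2,5-dimethylpyrrolidine by deconjugative α-alkylation with 2,2-dimethyloxirane, Teoc trapping and ene-chlorination.

Key step: step 4

Assumption: 1, 2, 4, 9, 14 and 19 are commercial, and the auxiliary enantiomer that induces the (3aR,7aR) series is chosen by trial.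

**Step 1**
Reactants: 1 trans-2,5-dimethylpyrrolidine (the antipode that furnishes 13 in step 4); 2 3-methylbut-2-enoyl chloride
Product: 3 1-(trans-2,5-dimethylpyrrolidin-1-yl)-3-methylbut-2-en-1-one
Conditions: 2 M aq NaOH, CH2Cl2, 0 °C → rt
Reagents that add atoms: none
Why: Schotten–Baumann N-acylation of the secondary amine should be clean, and any deconjugated amide formed through the ketene converges on the same dienolate in step 2.

**Step 2**
Reactants: 3 1-(trans-2,5-dimethylpyrrolidin-1-yl)-3-methylbut-2-en-1-one; 4 2,2-dimethyloxirane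
Product: 7 4-[(trans-2,5-dimethylpyrrolidin-1-yl)carbonyl]-2,5-dimethylhex-5-en-2-yl 2-(trimethylsilyl)ethyl carbonate (both C4 epimers), via lithium dienolate 5 (not isolated), via lithium alkoxide 6 (not isolated)
Conditions: LDA, THF, −78 °C; then 4, −78 → 25 °C; then Teoc-OSu, 0 → 25 °C; H2O work-up
Reagents that add atoms: 2,5-dioxopyrrolidin-1-yl 2-(trimethylsilyl)ethyl carbonate (Teoc-OSu), C[Si](C)(C)CCOC(=O)ON1C(=O)CCC1=O
Why: Deconjugative α-alkylation of the amide dienolate (γ-deprotonation, then SN2 opening of the epoxide at its CH2 by the α-carbon) followed by in situ O-acylation of the tertiary lithium alkoxide should give the carbonate, whose new α-stereocentre (both epimers) is erased again in step 4.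

**Step 3**
Reactants: 7 4-[(trans-2,5-dimethylpyrrolidin-1-yl)carbonyl]-2,5-dimethylhex-5-en-2-yl 2-(trimethylsilyl)ethyl carbonate
Product: 8 5-(chloromethyl)-4-[(trans-2,5-dimethylpyrrolidin-1-yl)carbonyl]-2-methylhex-5-en-2-yl 2-(trimethylsilyl)ethyl carbonate (both C4 epimers; used promptly)
Conditions: Ca(OCl)2, CO2 (s), CH2Cl2/H2O, 0 °C
Reagents that add atoms: calcium hypochlorite, [Ca+2].[O-]Cl.[O-]Cl
Why: Ene-type allylic chlorination by hypochlorous acid made in situ should transpose the isopropenyl double bond to give the 2-(chloromethyl)allyl unit, hydrogen being taken from the methyl group and not from the hindered, electron-poor α-CH.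

**Step 4**
Reactants: 8 5-(chloromethyl)-4-[(trans-2,5-dimethylpyrrolidin-1-yl)carbonyl]-2-methylhex-5-en-2-yl 2-(trimethylsilyl)ethyl carbonate; 9 1,2-dimethylcyclopentene (3 equiv)
Product: 13 1-[(3aR,7aR)-6-(chloromethyl)-3a,7a-dimethyl-4-oxo-2,3,3a,4,7,7a-hexahydro-1H-inden-5-yl]-2-methylpropan-2-yl 2-(trimethylsilyl)ethyl carbonate, via vinylketeniminium triflate 10 (not isolated), via ring-open tertiary cation 11 (not isolated), via cyclohexeniminium triflate 12 (not isolated)
Conditions: Tf2O, 2,6-di-tert-butyl-4-methylpyridine, (CH2Cl)2, −20 → 80 °C; then aq NaHCO3, 60 °C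
Reagents that add atoms: water, O
Why: Proposed new method: Tf2O and the hindered pyridine should convert the α-branched β,γ-unsaturated amide into vinylketeniminium 10, whose sp carbon (future C4) is attacked by the electron-rich tetrasubstituted alkene 9 to form the C4–C3a bond and the tertiary cyclopentyl cation 11, in which the cationic carbon (C7a) faces a 1-amino-1,3-diene. The diene terminus C7 then captures the cation (γ-alkylation of a dienamine, a 6-endo-trig cation–olefin closure) to close the cyclohexene ring through the C7–C7a bond and give the conjugated iminium 12, which water hydrolyses to the enone with release of the auxiliary. The closest known reaction type is the keteniminium–olefin [2+2] cycloaddition, which passes through the same kind of cation but closes at the α-carbon; here α-closure at C5 would give a four-membered iminium with three contiguous quaternary carbons and is expected to be reversible, so the unstrained conjugated iminium is the sink. C3a is set in the first bond formation by the C2-symmetric trans-2,5-dimethylpyrrolidinium unit, which differentiates the two enantiotopic faces at each end of the alkene, and C7a follows because the three-atom tether can deliver C7 only to the face of the planar cation that gives the cis-fused hydrindane. The step needs γ- over α-closure and freedom from cation 1,2-shifts and internal nucleophiles: the first is secured by strain and conjugation, the second by the enamine (not acyl) substituent on C3a at the cation stage, the third by masking the tertiary alcohol as a carbonate, by the non-nucleophilic base and by introducing the side-chain alkene and arene only afterwards.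

**Step 5**
Reactants: 14 4-methoxy-2-methylphenol
Product: 15 4-methoxy-2-methyl-1-(prop-2-en-1-yloxy)benzene
Conditions: allyl bromide, K2CO3, acetone, reflux
Reagents that add atoms: allyl bromide, C=CCBr
Why: Williamson O-allylation of the phenoxide should proceed without complication.

**Step 6**
Reactants: 15 4-methoxy-2-methyl-1-(prop-2-en-1-yloxy)benzene
Product: 17 2-allyl-4-methoxy-6-methylphenol, via cyclohexadienone 16 (not isolated)
Conditions: PhNEt2, 200 °C
Reagents that add atoms: none
Why: Aromatic Claisen rearrangement ([3,3]) to the only unsubstituted ortho carbon followed by tautomerisation of the dienone should give the ortho-allyl phenol, migration to the methyl-bearing ortho carbon being reversible and unproductive.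

**Step 7**
Reactants: 17 2-allyl-4-methoxy-6-methylphenol
Product: 18 (2-allyl-4-methoxy-6-methylphenoxy)tri(propan-2-yl)silane
Conditions: NaH, THF, 0 °C; TIPSCl, rt
Reagents that add atoms: chlorotri(propan-2-yl)silane, CC(C)[Si](Cl)(C(C)C)C(C)C
Why: Silylation of the sodium phenoxide should give a TIPS ether that survives the metathesis and the basic coupling and falls to fluoride at the end.

**Step 8**
Reactants: 18 (2-allyl-4-methoxy-6-methylphenoxy)tri(propan-2-yl)silane; 19 4,4,5,5-tetramethyl-2-(prop-1-en-2-yl)-1,3,2-dioxaborolane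
Product: 20 {4-methoxy-2-methyl-6-[(2Z)-3-(4,4,5,5-tetramethyl-1,3,2-dioxaborolan-2-yl)but-2-en-1-yl]phenoxy}tri(propan-2-yl)silane
Conditions: (H2IMes)(PCy3)Cl2Ru=CHPh (5 mol %), 1,4-benzoquinone (10 mol %), CH2Cl2, 40 °C
Reagents that add atoms: none
Why: Olefin cross-metathesis of the terminal alkene with the 1,1-disubstituted isopropenyl boronate should give the trisubstituted alkenyl boronate with the benzylic CH2 trans to the bulky boryl group (thermodynamic control), benzoquinone suppressing allyl-to-propenyl isomerisation.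

**Step 9**
Reactants: 13 1-[(3aR,7aR)-6-(chloromethyl)-3a,7a-dimethyl-4-oxo-2,3,3a,4,7,7a-hexahydro-1H-inden-5-yl]-2-methylpropan-2-yl 2-(trimethylsilyl)ethyl carbonate; 20 {4-methoxy-2-methyl-6-[(2Z)-3-(4,4,5,5-tetramethyl-1,3,2-dioxaborolan-2-yl)but-2-en-1-yl]phenoxy}tri(propan-2-yl)silane
Product: 21 1-[(3aR,7aR)-6-{(2E)-4-[5-methoxy-3-methyl-2-{[tri(propan-2-yl)silyl]oxy}phenyl]-2-methylbut-2-en-1-yl}-3a,7a-dimethyl-4-oxo-2,3,3a,4,7,7a-hexahydro-1H-inden-5-yl]-2-methylpropan-2-yl 2-(trimethylsilyl)ethyl carbonate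
Conditions: Pd(PPh3)4 (5 mol %), K3PO4, THF/H2O 10:1, 50 °C
Reagents that add atoms: none
Why: Suzuki–Miyaura allyl–alkenyl coupling should join the fragments, the π-allyl palladium from the primary allylic chloride being attacked at its CH2 terminus (the other terminus is fully substituted) with retention of the boronate geometry, which sets the E side-chain alkene.

**Step 10**
Reactants: 21 1-[(3aR,7aR)-6-{(2E)-4-[5-methoxy-3-methyl-2-{[tri(propan-2-yl)silyl]oxy}phenyl]-2-methylbut-2-en-1-yl}-3a,7a-dimethyl-4-oxo-2,3,3a,4,7,7a-hexahydro-1H-inden-5-yl]-2-methylpropan-2-yl 2-(trimethylsilyl)ethyl carbonate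
Product: 22 (3aR,7aR)-5-(2-hydroxy-2-methylpropyl)-6-[(2E)-4-(2-hydroxy-5-methoxy-3-methylphenyl)-2-methylbut-2-en-1-yl]-3a,7a-dimethyl-1,2,3,3a,7,7a-hexahydro-4H-inden-4-one (target)
Conditions: TBAF, AcOH, THF, 0 → 25 °C
Reagents that add atoms: none
Why: Fluoride should cleave the aryl silyl ether and attack the Teoc silicon to trigger β-elimination (ethene, CO2), freeing the tertiary alcohol under buffered conditions that should not isomerise the skipped diene.

**Compound list**
1 | trans-2,5-dimethylpyrrolidine (one enantiomer; configuration of the auxiliary not encoded in the SMILES of 1 or its derivatives) | CC1CCC(C)N1 | starting material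
2 | 3-methylbut-2-enoyl chloride | CC(C)=CC(Cl)=O | starting material
3 | 1-(trans-2,5-dimethylpyrrolidin-1-yl)-3-methylbut-2-en-1-one | CC(C)=CC(=O)N1C(C)CCC1C | intermediate
4 | 2,2-dimethyloxirane | CC1(C)CO1 | starting material
5 | lithium 1-(trans-2,5-dimethylpyrrolidin-1-yl)-3-methylbuta-1,3-dien-1-olate | C=C(C)C=C([O-])N1C(C)CCC1C.[Li+] | intermediate
6 | lithium 4-[(trans-2,5-dimethylpyrrolidin-1-yl)carbonyl]-2,5-dimethylhex-5-en-2-olate | C=C(C)C(CC(C)(C)[O-])C(=O)N1C(C)CCC1C.[Li+] | intermediate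
7 | 4-[(trans-2,5-dimethylpyrrolidin-1-yl)carbonyl]-2,5-dimethylhex-5-en-2-yl 2-(trimethylsilyl)ethyl carbonate (C4 epimers) | C=C(C)C(CC(C)(C)OC(=O)OCC[Si](C)(C)C)C(=O)N1C(C)CCC1C | intermediate
8 | 5-(chloromethyl)-4-[(trans-2,5-dimethylpyrrolidin-1-yl)carbonyl]-2-methylhex-5-en-2-yl 2-(trimethylsilyl)ethyl carbonate (C4 epimers) | C=C(CCl)C(CC(C)(C)OC(=O)OCC[Si](C)(C)C)C(=O)N1C(C)CCC1C | intermediate
9 | 1,2-dimethylcyclopentene | CC1=C(C)CCC1 | starting material
10 | 1-[3-(chloromethyl)-2-(2-methyl-2-{[2-(trimethylsilyl)ethoxy]carbonyloxy}propyl)buta-1,3-dien-1-ylidene]-trans-2,5-dimethylpyrrolidin-1-ium triflate | C=C(CCl)C(CC(C)(C)OC(=O)OCC[Si](C)(C)C)=C=[N+]1C(C)CCC1C.[O-]S(=O)(=O)C(F)(F)F | intermediate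
11 | 2-[3-(chloromethyl)-1-(trans-2,5-dimethylpyrrolidin-1-yl)-2-(2-methyl-2-{[2-(trimethylsilyl)ethoxy]carbonyloxy}propyl)buta-1,3-dien-1-yl]-1,2-dimethylcyclopentan-1-ylium triflate (quaternary carbon configured as C3a of 13; C7–C7a bond not yet formed) | C=C(CCl)C(CC(C)(C)OC(=O)OCC[Si](C)(C)C)=C(N1C(C)CCC1C)[C@]2(C)CCC[C+]2C.[O-]S(=O)(=O)C(F)(F)F | intermediate
12 | 1-[(3aR,7aR)-6-(chloromethyl)-3a,7a-dimethyl-5-(2-methyl-2-{[2-(trimethylsilyl)ethoxy]carbonyloxy}propyl)-1,2,3,3a,7,7a-hexahydro-4H-inden-4-ylidene]-trans-2,5-dimethylpyrrolidin-1-ium triflate | ClCC1=C(CC(C)(C)OC(=O)OCC[Si](C)(C)C)C(=[N+]2C(C)CCC2C)[C@]3(C)CCC[C@]3(C)C1.[O-]S(=O)(=O)C(F)(F)F | intermediate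
13 | 1-[(3aR,7aR)-6-(chloromethyl)-3a,7a-dimethyl-4-oxo-2,3,3a,4,7,7a-hexahydro-1H-inden-5-yl]-2-methylpropan-2-yl 2-(trimethylsilyl)ethyl carbonate | ClCC1=C(CC(C)(C)OC(=O)OCC[Si](C)(C)C)C(=O)[C@]2(C)CCC[C@]2(C)C1 | intermediate
14 | 4-methoxy-2-methylphenol | COc1ccc(O)c(C)c1 | starting material
15 | 4-methoxy-2-methyl-1-(prop-2-en-1-yloxy)benzene | C=CCOc1ccc(OC)cc1C | intermediate
16 | 6-allyl-4-methoxy-2-methylcyclohexa-2,4-dien-1-one | C=CCC1C=C(OC)C=C(C)C1=O | intermediate
17 | 2-allyl-4-methoxy-6-methylphenol | C=CCc1cc(OC)cc(C)c1O | intermediate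
18 | (2-allyl-4-methoxy-6-methylphenoxy)tri(propan-2-yl)silane | C=CCc1cc(OC)cc(C)c1O[Si](C(C)C)(C(C)C)C(C)C | intermediate
19 | 4,4,5,5-tetramethyl-2-(prop-1-en-2-yl)-1,3,2-dioxaborolane | CC(=C)B1OC(C)(C)C(C)(C)O1 | starting material
20 | {4-methoxy-2-methyl-6-[(2Z)-3-(4,4,5,5-tetramethyl-1,3,2-dioxaborolan-2-yl)but-2-en-1-yl]phenoxy}tri(propan-2-yl)silane | C/C(B1OC(C)(C)C(C)(C)O1)=C\Cc1cc(OC)cc(C)c1O[Si](C(C)C)(C(C)C)C(C)C | intermediate
21 | 1-[(3aR,7aR)-6-{(2E)-4-[5-methoxy-3-methyl-2-{[tri(propan-2-yl)silyl]oxy}phenyl]-2-methylbut-2-en-1-yl}-3a,7a-dimethyl-4-oxo-2,3,3a,4,7,7a-hexahydro-1H-inden-5-yl]-2-methylpropan-2-yl 2-(trimethylsilyl)ethyl carbonate | COc1cc(C)c(O[Si](C(C)C)(C(C)C)C(C)C)c(C/C=C(\C)CC2=C(CC(C)(C)OC(=O)OCC[Si](C)(C)C)C(=O)[C@]3(C)CCC[C@]3(C)C2)c1 | intermediate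
22 | (3aR,7aR)-5-(2-hydroxy-2-methylpropyl)-6-[(2E)-4-(2-hydroxy-5-methoxy-3-methylphenyl)-2-methylbut-2-en-1-yl]-3a,7a-dimethyl-1,2,3,3a,7,7a-hexahydro-4H-inden-4-one | COc1cc(C)c(O)c(C/C=C(\C)CC2=C(CC(C)(C)O)C(=O)[C@]3(C)CCC[C@]3(C)C2)c1 | target

**Step count:** 10 steps in total; longest linear sequence 6 steps (1 → 2 → 3 → 4 → 9 → 10; the arene branch 5 → 6 → 7 → 8 → 9 → 10 is equally long).

**Steps most likely to fail**

Step 4 (proposed new method). The congested keteniminium carbon may fail to engage the tetrasubstituted alkene, or the chiral ammonium unit may discriminate the two faces at each end of the alkene poorly. The fallback is photochemical, uses known reactions, sets out from 4 and 9 and returns at 13. The lithium dienolate of commercial 2,2,6-trimethyl-4H-1,3-dioxin-4-one would be alkylated at the γ-methyl with epoxide 4 and trapped with Teoc-OSu to give the dioxinone carbonate F1. Irradiation (300 nm, MeCN/acetone) of F1 with 9 should give the de Mayo-type cyclobutane photoadduct F2, in which both methyl-bearing carbons are already cis. K2CO3/MeOH would open the acetonide, and retro-aldol fragmentation of the cyclobutanol should give the δ-keto ester F3. LiHMDS would close F3 (Dieckmann) to the bicyclic 1,3-dione F4, and Tf2O/2,6-lutidine should triflate the less hindered enol oxygen to give the β-triflyloxy enone F5. Stille coupling with (tributylstannyl)methanol would give the hydroxymethyl enone F6, and PPh3/NCS (Appel) would convert it into racemic 13. Preparative chiral SFC would then remove the (3aS,7aS) enantiomer F7 and deliver 13.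

Step 2. The delocalised, hindered dienolate may open the 1,1-disubstituted epoxide too slowly, so that proton transfer or γ-attack takes over. The fallback sets out from 3 and returns at 7. The same dienolate 5 would be alkylated at the α-carbon with methyl bromoacetate to give the amido ester F8. MeMgBr (2.2 equiv, THF, 0 °C; the hindered tertiary amide is inert) should convert the ester into the tertiary alcohol F9. KHMDS and Teoc-OSu would then give 7.

Step 9. Aqueous base may solvolyse the allylic chloride, or the palladium dienolate may be protonated (net reduction) before transmetalation from boron. The fallback is a base-free Negishi route that sets out from 20 and 13 and returns at 21. Iododeboronation of 20 with N-iodosuccinimide (retention of geometry) should give the alkenyl iodide F10. t-BuLi (−78 °C) and then ZnCl2 would convert it into the alkenylzinc chloride F11, which should couple with 13 under Pd(PPh3)4 in THF to give 21.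

**Further compounds**
F1 | step 4 | 2-methyl-4-(2,2-dimethyl-4-oxo-4H-1,3-dioxin-6-yl)butan-2-yl 2-(trimethylsilyl)ethyl carbonate | CC1(C)OC(=O)C=C(CCC(C)(C)OC(=O)OCC[Si](C)(C)C)O1
F2 | step 4 | dioxinone–1,2-dimethylcyclopentene [2+2] photoadduct (racemic, cis ring fusions) | O=C1OC(C)(C)OC2(CCC(C)(C)OC(=O)OCC[Si](C)(C)C)C1C1(C)CCCC21C
F3 | step 4 | methyl 2-[cis-1,2-dimethyl-2-(4-methyl-4-{[2-(trimethylsilyl)ethoxy]carbonyloxy}pentanoyl)cyclopentyl]acetate (racemic) | COC(=O)CC1(C)CCCC1(C)C(=O)CCC(C)(C)OC(=O)OCC[Si](C)(C)C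
F4 | step 4 | 1-(cis-3a,7a-dimethyl-4,6-dioxooctahydro-1H-inden-5-yl)-2-methylpropan-2-yl 2-(trimethylsilyl)ethyl carbonate (racemic) | O=C1CC2(C)CCCC2(C)C(=O)C1CC(C)(C)OC(=O)OCC[Si](C)(C)C
F5 | step 4 | cis-3a,7a-dimethyl-5-(2-methyl-2-{[2-(trimethylsilyl)ethoxy]carbonyloxy}propyl)-4-oxo-2,3,3a,4,7,7a-hexahydro-1H-inden-6-yl trifluoromethanesulfonate (racemic) | O=C1C(CC(C)(C)OC(=O)OCC[Si](C)(C)C)=C(OS(=O)(=O)C(F)(F)F)CC2(C)CCCC12C
F6 | step 4 | 1-[cis-6-(hydroxymethyl)-3a,7a-dimethyl-4-oxo-2,3,3a,4,7,7a-hexahydro-1H-inden-5-yl]-2-methylpropan-2-yl 2-(trimethylsilyl)ethyl carbonate (racemic) | O=C1C(CC(C)(C)OC(=O)OCC[Si](C)(C)C)=C(CO)CC2(C)CCCC12C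
F7 | step 4 | 1-[(3aS,7aS)-6-(chloromethyl)-3a,7a-dimethyl-4-oxo-2,3,3a,4,7,7a-hexahydro-1H-inden-5-yl]-2-methylpropan-2-yl 2-(trimethylsilyl)ethyl carbonate (enantiomer of 13) | ClCC1=C(CC(C)(C)OC(=O)OCC[Si](C)(C)C)C(=O)[C@@]2(C)CCC[C@@]2(C)C1
F8 | step 2 | methyl 3-[(trans-2,5-dimethylpyrrolidin-1-yl)carbonyl]-4-methylpent-4-enoate (C3 epimers) | COC(=O)CC(C(C)=C)C(=O)N1C(C)CCC1C
F9 | step 2 | 1-(trans-2,5-dimethylpyrrolidin-1-yl)-4-hydroxy-4-methyl-2-(prop-1-en-2-yl)pentan-1-one (C2 epimers) | C=C(C)C(CC(C)(C)O)C(=O)N1C(C)CCC1C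
F10 | step 9 | {2-[(2E)-3-iodobut-2-en-1-yl]-4-methoxy-6-methylphenoxy}tri(propan-2-yl)silane | C/C(I)=C\Cc1cc(OC)cc(C)c1O[Si](C(C)C)(C(C)C)C(C)C
F11 | step 9 | chloro{(2E)-4-[5-methoxy-3-methyl-2-{[tri(propan-2-yl)silyl]oxy}phenyl]but-2-en-2-yl}zinc | C/C([Zn]Cl)=C\Cc1cc(OC)cc(C)c1O[Si](C(C)C)(C(C)C)C(C)C
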